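**Plan**
1. Retrosynthetic cuts: two helpers are put back first, Br on C8 and a methyl on the ring-A 2'-OH. Then C4–C4a and O1–C2 of the pyran are cut together, which releases 3-methylbut-2-enal. Last, the ketone–C1' bond is cut, giving 4-bromo-3,5-dihydroxybenzoic acid and 1,3,5-trimethoxybenzene.
2. Enabling feature: the pyran ring O1–C2–C3=C4–C4a=C8a is a closed 1-oxatriene. Its open form O1=C8a–C4a=C4–C3=C2 is the o-quinone methide of ring B, the dehydrated adduct of the phenol carbon C4a–H and an enal, so one condensation/oxa-6π cascade makes both bonds.
3. Ring B without the pyran is a 5-aroylresorcinol with a mirror plane. Its two OH groups are equivalent, and so are its two carbons next to the ketone. The carbon between the OH groups (later C8) is the only rival site and normally the preferred one. The bought-in Br closes it, acidifies the phenols, and later tempers the acid lability of the chromene.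
4. Forward order: both benzene rings are bought and step 1 joins them through the ketone. Step 2 builds the only new ring (the pyran) and desymmetrises ring B. Steps 3 and 4 remove the helpers, O-methyl first and then Br.
5. Stereochemistry: none has to be set, because C2 carries two methyl groups and C3=C4 is cis by ring constraint.

Key step: step 2

Remark: the SMILES holds no stereocentre, and rotation about the aryl–carbonyl bonds of this tri-ortho-substituted benzophenone is fast at room temperature. The target is therefore achiral and no enantiocontrol is required. Chromene numbering is used for the bicycle and primes for ring A.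

Step 1
Reactants: 1 4-bromo-3,5-dihydroxybenzoic acid; 2 1,3,5-trimethoxybenzene
Product: 5 (4-bromo-3,5-dihydroxyphenyl)(2,4,6-trimethoxyphenyl)methanone, via mixed anhydride 3 (not isolated), via ketone bis(trifluoroacetate) 4 (not isolated)
Conditions: TFAA (4 equiv), CH2Cl2, 0 °C to rt, evaporate; 2 (1.1 equiv), CH2Cl2, rt to 40 °C; then MeOH, rt
Reagents that add atoms: none
Why: Friedel–Crafts acylation through the mixed carboxylic–trifluoroacetic anhydride: TFAA activates the acid and also caps both phenols as transient trifluoroacetates (no depside formation, no acid-induced bromine transfer to 2), the threefold-symmetric and very nucleophilic arene 2 can give only one ketone, which is deactivated against a second acylation, and aryl trifluoroacetates are cleaved by neutral methanol.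

Step 2
Reactants: 5 (4-bromo-3,5-dihydroxyphenyl)(2,4,6-trimethoxyphenyl)methanone; 6 3-methylbut-2-enal
Product: 8 (8-bromo-7-hydroxy-2,2-dimethyl-2H-chromen-5-yl)(2,4,6-trimethoxyphenyl)methanone, via o-quinone methide 7 (not isolated)
Conditions: 6 (1.2 equiv), ethylenediammonium diacetate (20 mol %), xylene, 130 °C
Reagents that add atoms: none
Why: This is the formal [3+3] annulation of a phenol with an enal (iminium-catalysed aldol-type C-alkylation, elimination to an o-quinone methide, oxa-6π electrocyclisation), the standard entry to 2,2-dimethyl-2H-chromenes from resorcinols. The diamine salt turns 6 into its iminium ion, ring B attacks it through the ortho carbon next to the ketone (C4–C4a bond), and loss of the amine gives the (Z)-quinone methide 7, whose alkenyl chain points toward the ring carbonyl oxygen and away from the aroyl group. The pyran ring then closes by thermal disrotatory oxa-6π electrocyclisation of the 1-oxatriene O=C8a–C4a=C4–C3=C2 (O1–C2 bond), driven by rearomatisation of ring B; no stereocentre arises because C2 bears two methyl groups. Site selectivity rests on the substrate: Br occupies the carbon between the two OH groups, and the two remaining ortho carbons and the two OH groups are related by the mirror plane of ring B, so every productive event gives the same constitution and also tells the two phenols apart. Ring A cannot compete, since without a free OH it has no path to a quinone methide and additions at its CH positions stay reversible. A second annulation at C6 would put a fourth ortho substituent around the ketone and is held back by that strain and by the small excess of 6.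

Step 3
Reactants: 8 (8-bromo-7-hydroxy-2,2-dimethyl-2H-chromen-5-yl)(2,4,6-trimethoxyphenyl)methanone
Product: 10 (8-bromo-7-hydroxy-2,2-dimethyl-2H-chromen-5-yl)(2-hydroxy-4,6-dimethoxyphenyl)methanone, via boron chelate 9 (not isolated)
Conditions: BCl3 (2.5 equiv, 1 M in CH2Cl2), CH2Cl2, −78 to −20 °C; then H2O
Reagents that add atoms: none
Why: Chelation-directed aryl methyl ether cleavage: BCl3 binds the ketone oxygen and one flanking methoxy oxygen in a six-membered chelate, chloride removes only that methyl group, chelate 9 switches off the second ortho-methoxy group while the para-methoxy group has no such assistance, and the brominated, O-borylated, acyl-substituted chromene should resist protonation at C3 at low temperature.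

Step 4
Reactants: 10 (8-bromo-7-hydroxy-2,2-dimethyl-2H-chromen-5-yl)(2-hydroxy-4,6-dimethoxyphenyl)methanone
Product: 11 (7-hydroxy-2,2-dimethyl-2H-chromen-5-yl)(2-hydroxy-4,6-dimethoxyphenyl)methanone
Conditions: Pd(OAc)2 (5 mol %), dppf (6 mol %), HCO2Na (3 equiv), DMF, 90 °C
Reagents that add atoms: none
Why: Palladium-catalysed formate hydrodehalogenation (oxidative addition into C8–Br, formate exchange, loss of CO2, C–H reductive elimination) works without H2 or a metal surface and should leave the C3=C4 double bond, the hindered ketone and the phenols untouched.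

**Compound list**
1 | 4-bromo-3,5-dihydroxybenzoic acid | OC(=O)c1cc(O)c(Br)c(O)c1 | starting material
2 | 1,3,5-trimethoxybenzene | COc1cc(OC)cc(OC)c1 | starting material
3 | 4-bromo-3,5-bis(trifluoroacetoxy)benzoic trifluoroacetic anhydride | O=C(OC(=O)C(F)(F)F)c1cc(OC(=O)C(F)(F)F)c(Br)c(OC(=O)C(F)(F)F)c1 | intermediate
4 | [4-bromo-3,5-bis(trifluoroacetoxy)phenyl](2,4,6-trimethoxyphenyl)methanone | COc1cc(OC)c(C(=O)c2cc(OC(=O)C(F)(F)F)c(Br)c(OC(=O)C(F)(F)F)c2)c(OC)c1 | intermediate
5 | (4-bromo-3,5-dihydroxyphenyl)(2,4,6-trimethoxyphenyl)methanone | COc1cc(OC)c(C(=O)c2cc(O)c(Br)c(O)c2)c(OC)c1 | intermediate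
6 | 3-methylbut-2-enal | CC(C)=CC=O | starting material
7 | (6Z)-2-bromo-3-hydroxy-6-(3-methylbut-2-en-1-ylidene)-5-(2,4,6-trimethoxybenzoyl)cyclohexa-2,4-dien-1-one | CC(C)=C/C=C1\C(=O)C(Br)=C(O)C=C1C(=O)c2c(OC)cc(OC)cc2OC | intermediate
8 | (8-bromo-7-hydroxy-2,2-dimethyl-2H-chromen-5-yl)(2,4,6-trimethoxyphenyl)methanone | COc1cc(OC)c(C(=O)c2cc(O)c(Br)c3c2C=CC(C)(C)O3)c(OC)c1 | intermediate
9 | 7-O,2'-O-bis(dichloroboryl) derivative of 10 (ring-A boron chelated by the ketone oxygen, drawn without the dative bond) | COc1cc(OB(Cl)Cl)c(C(=O)c2cc(OB(Cl)Cl)c(Br)c3c2C=CC(C)(C)O3)c(OC)c1 | intermediate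
10 | (8-bromo-7-hydroxy-2,2-dimethyl-2H-chromen-5-yl)(2-hydroxy-4,6-dimethoxyphenyl)methanone | COc1cc(O)c(C(=O)c2cc(O)c(Br)c3c2C=CC(C)(C)O3)c(OC)c1 | intermediate
11 | (7-hydroxy-2,2-dimethyl-2H-chromen-5-yl)(2-hydroxy-4,6-dimethoxyphenyl)methanone (CNP0142929.0, achiral) | COc1cc(O)c(C(=O)c2cc(O)cc3c2C=CC(C)(C)O3)c(OC)c1 | target

Total step count: 4. Longest linear sequence: 4.

**Steps most likely to fail**

Step 2. C–C bond formation at the ring carbon wedged between the aroyl group and the OH may be slow on this deactivated ring. Self-condensation of the enal or a second annulation could then overtake the wanted event.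
- Fallback (from 5, back at 8): the two bonds are made one after the other.
- One phenol of 5 is O-alkylated with 3-chloro-3-methylbut-1-yne (K2CO3, KI, cat. CuI, acetone, 50 °C) to the aryl 1,1-dimethylpropargyl ether F1.
- Heating in N,N-diethylaniline at about 180 °C starts the aromatic propargyl Claisen rearrangement. It is intramolecular and so depends far less on crowding and ring nucleophilicity.
- Bromine again leaves only the carbon next to the ketone for a productive shift.
- The allenylphenol F2 passes by a 1,5-hydrogen shift into the same quinone methide 7, which closes to 8.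

Step 3. Acid set free at the phenol may attack the C3=C4 double bond (HCl addition, cationic oligomerisation), or a second methyl group may be lost.
- Fallback (from 5, back at 10): demethylation and annulation change places, so no Lewis acid ever meets the chromene.
- BCl3 (3.5 equiv, CH2Cl2, −78 to 0 °C, then water) converts 5 via the tris(dichloroboryl) aryloxide F3 into the trihydroxy ketone F4.
- F4 is annulated with 6 using Ca(OH)2 in MeOH at rt. Only the acidic, bromine-flanked ring-B phenols are ionised there, while the ring-A OH stays locked in its hydrogen bond to the ketone.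
- The quinone methide F5 closes to 10.

Step 4. Oxidative addition into a C–Br bond flanked by two oxygen donors, one of them partly a phenolate, may be sluggish. That would leave time for transfer hydrogenation of C3=C4.
- Fallback (from 10, back at 11): the substrate is changed rather than the catalyst.
- Both phenols are acetylated (Ac2O, pyridine, cat. DMAP, rt) to the bromo diacetate F6. This turns the donor next to bromine into an acceptor and removes the phenolate.
- The formate reduction then gives the diacetate F7.
- Catalytic K2CO3 in MeOH releases 11.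

**Further compounds**
F1 | step 2 | {4-bromo-3-hydroxy-5-[(2-methylbut-3-yn-2-yl)oxy]phenyl}(2,4,6-trimethoxyphenyl)methanone | COc1cc(OC)c(C(=O)c2cc(O)c(Br)c(OC(C)(C)C#C)c2)c(OC)c1
F2 | step 2 | [4-bromo-3,5-dihydroxy-2-(3-methylbuta-1,2-dien-1-yl)phenyl](2,4,6-trimethoxyphenyl)methanone | COc1cc(OC)c(C(=O)c2cc(O)c(Br)c(O)c2C=C=C(C)C)c(OC)c1
F3 | step 3 | 3-O,5-O,2'-O-tris(dichloroboryl) derivative of F4 (drawn without the dative bond) | COc1cc(OB(Cl)Cl)c(C(=O)c2cc(OB(Cl)Cl)c(Br)c(OB(Cl)Cl)c2)c(OC)c1
F4 | step 3 | (4-bromo-3,5-dihydroxyphenyl)(2-hydroxy-4,6-dimethoxyphenyl)methanone | COc1cc(O)c(C(=O)c2cc(O)c(Br)c(O)c2)c(OC)c1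
F5 | step 3 | (6Z)-2-bromo-3-hydroxy-5-(2-hydroxy-4,6-dimethoxybenzoyl)-6-(3-methylbut-2-en-1-ylidene)cyclohexa-2,4-dien-1-one | CC(C)=C/C=C1\C(=O)C(Br)=C(O)C=C1C(=O)c2c(O)cc(OC)cc2OC
F6 | step 4 | 2-[(7-acetoxy-8-bromo-2,2-dimethyl-2H-chromen-5-yl)carbonyl]-3,5-dimethoxyphenyl acetate | COc1cc(OC(C)=O)c(C(=O)c2cc(OC(C)=O)c(Br)c3c2C=CC(C)(C)O3)c(OC)c1
F7 | step 4 | 2-[(7-acetoxy-2,2-dimethyl-2H-chromen-5-yl)carbonyl]-3,5-dimethoxyphenyl acetate | COc1cc(OC(C)=O)c(C(=O)c2cc(OC(C)=O)cc3c2C=CC(C)(C)O3)c(OC)c1
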